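The numbers in the tables come from a simulation with made-up constants, and the scatter is random.

A factor of 1.40 separates this flask from the blue run. This stretch is the blue run's [catalyst] divided by the flask's [catalyst], and if every rate is first order in catalyst it counts the flask minutes that match one blue minute. Equal [catalyst] is the zero of this scale: a stretch of one, with both flasks on the same clock.

in all of them: catalyst 1 mol%

| charge | substrate | remark | time |
|---|---|---|---|
| blue | 2.8 M | run made earlier |  |
| flask | 2.0 M |  | 2.0 min |

blue run (percent of the substrate charged)

| time / min | target / % | substrate / % |
|---|---|---|
| 0.167 | 18.3 | 77.7 |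
| 0.250 | 22.4 | 68.0 |
| 0.417 | 27.0 | 56.0 |
| 0.667 | 26.8 | 39.8 |
| 1.00 | 22.1 | 28.4 |
| 1.50 | 14.9 | 16.2 |
| 2.50 | 7.8 | 5.9 |

(each reading ± 0.5 percentage points)

- what may be going on: target + catalyst <-> isomer of the product A + catalyst; isomer of the product A + catalyst <-> isomer of the product B + catalyst; substrate + catalyst <-> target + catalyst
- no earlier run changes the charge of catalyst; that part of a forecast is a guess

1. when, up to 2.0 min, the flask holds most target
2. the amount of target, in percent of the substrate charged, at that time
3. the first time at which target reaches 14%, in the same percent, in min

Take the settings in turn. The substrate charge falls from 2.8 M to 2.0 M, and at a fixed loading [catalyst] falls with it, from 0.0280 M to 0.0200 M. Every proposed step carries catalyst on both sides, so each is pseudo-first-order at constant [catalyst]. If each is also first order in catalyst, the percent curves keep their shape and their time axis lengthens by the stretch. The peak height therefore stays near the blue reading of 27.0%.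

The loading stays at 1 mol% and no earlier run changes the charge of catalyst, so that order in catalyst is a guess. In the blue run, the near-equal readings at 0.417 min and 0.667 min put the peak near their midpoint, 0.542 min, which gives about 0.759 min in this flask. The limit of 2.0 min lies later than that, so by this reckoning the peak falls inside it. A straight line from zero to the first blue target reading puts 14% of target at about 0.179 min in this flask.

The forecast, holding that “the time axis stretches by 1.4”, gives 27.2% at 0.73 min, slightly earlier than this reckoning, and 0.163 min for the level.

The flask gives 27.4% at 0.705 min, and 0.159 min for the level.

    target + catalyst ⇌ isomer of the product A + catalyst, rate k1*[catalyst]*[target] forward; the back reaction follows from the equilibrium constant (K = 17.0, k = 1.40 M⁻¹ s⁻¹)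
    isomer of the product A + catalyst ⇌ isomer of the product B + catalyst, rate k2*[catalyst]*[isomer of the product A] forward; the back reaction follows from the equilibrium constant (K = 0.180, k = 2.80 M⁻¹ s⁻¹)
    substrate + catalyst ⇌ target + catalyst, rate k3*[substrate]*[catalyst] forward; the back reaction follows from the equilibrium constant (K = 2.50, k = 0.950 M⁻¹ s⁻¹)

At 0.516 min the flask still made target 1.28 times faster than it used it, net. By 2.00 min target had fallen to 16.0%, with isomer of the product A at 56.3%. Divided by the stretch, that end matches 1.43 min of blue time, beside the blue reading of 14.9% target at 1.50 min. The flask charged with 0.4 mol% catalyst reaches 0.571 min of blue time in 2.0 min, which lies between the blue substrate readings of 56.0% at 0.417 min and 39.8% at 0.667 min, and it holds 45.6% substrate.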